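All runs come from a simulation with constants of no real substance.

One minute at the east run's 13 °C carries a fixed fraction of the target then present over into over-reaction product. Set against the minutes a flask stands, that fraction chooses the next flask.

all flasks: substrate 0.050 M

| run | coupling partner | free catalyst | temperature | remark | time |
|---|---|---|---|---|---|
| north-west | 0.040 M | 1 mM | −20 °C | run made earlier |  |
| east | 0.090 M | 1 mM | 13 °C | run made earlier |  |
| Thursday's | 0.0600 M | 1.0 mM | −35 °C |  | 25 min |
| Monday's | 0.0600 M | 1.0 mM | 25 °C |  | 25 min |
| Sunday's | 0.0600 M | 1.0 mM | −5 °C |  | 25 min |

north-west run (percent of the substrate charged)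

| time / min | target / % | over-reaction product / % |
|---|---|---|
| 1.33 | 0.3 | 0 |
| 2.50 | 0.9 | 0 |
| 4.00 | 2.1 | 0.3 |
| 5.00 | 2.9 | 0.4 |
| 6.00 | 3.3 | 0 |
| 8.00 | 4.7 | 0 |

east run (percent of the substrate charged)

| time / s | target / % | over-reaction product / % |
|---|---|---|
| 15.0 | 2.3 | 0 |
| 30.0 | 5.1 | 0.2 |
| 40.0 | 6.2 | 0 |
| 60.0 | 10.0 | 0.7 |
| 80.0 | 12.5 | 0.6 |

(readings scatter by 0.3 percentage points)

* the best flask by share of target in all that became target or over-reaction product; "all alike" if 1.5 percentage points covers them all (Thursday's / Monday's / Sunday's / all alike)
* share of target in all that became target or over-reaction product, Thursday's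
* share of target in all that became target or over-reaction product, Monday's
* share of target in all that became target or over-reaction product, Sunday's



Target made at a steady pace has on average stood for half of the elapsed time, so over-reaction product over target reads half the loss per minute times the elapsed minutes. The last two east readings give:

loss per minute = 2 × (sum of over-reaction product) / (sum of target × time) = 0.0975 /min

over 25 min at that temperature: 2.44

share = 1 / (1 + loss number / 2) = 45.1%

This product of loss per minute and minutes stood is the loss number. Its zero of scale is 2, where over-reaction product equals target and the share, or selectivity, is 50.0%. The value is a reading, uncertain by about a third.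

The north-west readings of over-reaction product are too close to the scatter to show how the loss moves with temperature. My own reckoning therefore assumes that it moves as the making does, which gained 16.0-fold from the north-west run to the east run, partner change included:

Thursday's: loss number 0.0434, share 97.9%

Sunday's: 4.53-fold below east, loss number 0.538, share 78.8%

Monday's: loss number 6.67, share 23.1%

Thursday's is the flask to charge, with a share higher than the other two.

The forecast also names Thursday's, with 96%, 54% and 80% for Thursday's, Monday's and Sunday's: “Selectivity therefore follows conversion, and the coldest flask is best.” It parts from my reckoning on Monday's, 54% against 23.1%.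

The flasks give >99.9% for Thursday's, 1.21% for Monday's and 95.2% for Sunday's, so the best is Thursday's.

    substrate + free catalyst → catalyst intermediate A (k = 5.40 /M/s, Ea = 43.0 kJ/mol)
    catalyst intermediate A ⇌ catalyst intermediate B (K = 0.890, k = 0.910 /s, Ea = 62.0 kJ/mol, ΔH = −10.0 kJ/mol)
    coupling partner + catalyst intermediate B ⇌ catalyst intermediate C (K = 19.0 /M, k = 98.0 /M/s, Ea = 41.0 kJ/mol, ΔH = −5.00 kJ/mol)
    catalyst intermediate C → free catalyst + target (k = 64.0 /s, Ea = 62.0 kJ/mol)
    target → over-reaction product (k = 0.00390 /s, Ea = 92.0 kJ/mol)
    (constants at 25 °C)

Between Monday's and Thursday's, what the temperature does to the conversion of target into over-reaction product is the largest single effect on the difference in share: without it that difference shrinks from 99 percentage points to 0.021 points, an effect of 99 points, against 16 points for the conversion of catalyst intermediate A into catalyst intermediate B. Sunday's flask reads a loss number of 0.100 at 25.0 min, below the 2.44 read, with its scatter, off the east run for the same minutes at 13 °C. The neighbouring flask, Sunday's with 0.400 of the catalyst charge, ends with less target, 22.6% against 49.2%, yet reads a loss number of 0.0954, and its share stands at 95.4%.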